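**Retrosynthetic overview**

- Target 23 comes from phenol 22 by hydrogenolysis of the two benzyl ethers on ring B; 22 comes from the methyl enol ether 18 by α'-selenation and selenoxide elimination, and 18 from dione 17 by O-methylation.
- Feature: ring A (C1' carries the C14 chain, C3' the OH, C5' the OMe) is the aromatized mono-methyl enol ether of a 5-alkylcyclohexane-1,3-dione whose mirror plane runs through C1' and C4', so the two ring oxygens are equivalent until one is methylated.
- Key disconnection: ring A bonds C1'–C6' (Michael) and C4'–C5' (Claisen) lead back to E-enone 12 and dimethyl malonate 13.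
- Enone 12 comes from aldehyde 10 by Wittig reaction; 10 from ester 8; 8 from a Negishi sp3–sp2 coupling of the alkylzinc made from bromo ester 6 (from lactone 4) with aryl bromide 3 (from 5-bromoresorcinol 1).
- Ring order: ring B is bought as an arene; ring A is the only ring formed (step 7) and is aromatized in steps 9 and 10.

Key step: step 7

Remark on the chemistry: the target is achiral. The stereocentres that appear in 9, 14–16 and 18–20 are formed without control (racemates; 19 and 20 mainly 5,6-trans) and all have vanished after step 10.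

**Step 1**
Reactants: 1 5-bromoresorcinol (5-bromobenzene-1,3-diol); 2 benzyl bromide (2.2 equiv in all)
Product: 3 1,3-bis(benzyloxy)-5-bromobenzene
Conditions: BnBr (2.2 equiv), K2CO3, DMF, 60 °C
Reagents that add atoms: benzyl bromide (second equivalent), BrCc1ccccc1
Why: Twofold Williamson ether synthesis, in which each of the two phenoxides displaces the bromide of one molecule of benzyl bromide by SN2 while the aryl bromide is inert to carbonate.

**Step 2**
Reactants: 4 ω-pentadecalactone (oxacyclohexadecan-2-one)
Product: 5 15-bromopentadecanoic acid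
Conditions: HBr (33% in AcOH), H2SO4 (cat.), 80 °C; then H2O
Reagents that add atoms: hydrogen bromide, Br
Why: Acid-mediated lactone ring opening, in which bromide displaces the activated primary C15–O bond by SN2, the standard way from a macrolactone to an ω-bromo acid.

**Step 3**
Reactants: 5 15-bromopentadecanoic acid
Product: 6 methyl 15-bromopentadecanoate
Conditions: MeOH, H2SO4 (cat.), reflux
Reagents that add atoms: methanol, CO
Why: Fischer esterification, under which the unactivated primary bromide is not solvolysed.

**Step 4**
Reactants: 6 methyl 15-bromopentadecanoate; 3 1,3-bis(benzyloxy)-5-bromobenzene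
Product: 8 methyl 15-[3,5-bis(benzyloxy)phenyl]pentadecanoate, via the alkylzinc bromide 7 (not isolated)
Conditions: Zn dust (1.5 equiv), I2 (5 mol%), DMA, 80 °C; then 3, Pd(OAc)2 (2 mol%), SPhos (2-dicyclohexylphosphino-2',6'-dimethoxybiphenyl, 4 mol%), THF, 50 °C
Reagents that add atoms: none
Why: Negishi coupling, in which zinc inserts directly into the primary C–Br bond without touching the ester and the zerovalent palladium catalyst formed from Pd(OAc)2 and the bulky biaryl phosphine joins the primary alkyl group to the aryl bromide faster than β-hydride elimination.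

**Step 5**
Reactants: 8 methyl 15-[3,5-bis(benzyloxy)phenyl]pentadecanoate
Product: 10 15-[3,5-bis(benzyloxy)phenyl]pentadecanal, via the aluminium hemiacetal 9 (not isolated)
Conditions: (iBu)2AlH (1.1 equiv), CH2Cl2, −78 °C; MeOH quench at −78 °C, then aq. KNaC4H4O6 (potassium sodium tartrate)
Reagents that add atoms: none
Why: Partial ester reduction with (iBu)2AlH, in which the tetrahedral aluminium hemiacetal persists at −78 °C and releases the aldehyde only on hydrolysis, the benzyl ethers being inert.

**Step 6**
Reactants: 10 15-[3,5-bis(benzyloxy)phenyl]pentadecanal; 11 acetylmethylenetriphenylphosphorane (1-(triphenylphosphoranylidene)propan-2-one)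
Product: 12 (3E)-18-[3,5-bis(benzyloxy)phenyl]octadec-3-en-2-one
Conditions: 11 (1.3 equiv), toluene, 90 °C
Reagents that add atoms: none
Why: Wittig olefination with a carbonyl-stabilized ylide, which should give the E-enone selectively from an unhindered aliphatic aldehyde.

**Step 7**
Reactants: 12 (3E)-18-[3,5-bis(benzyloxy)phenyl]octadec-3-en-2-one; 13 dimethyl malonate
Product: 17 5-{14-[3,5-bis(benzyloxy)phenyl]tetradecyl}cyclohexane-1,3-dione, via the Michael adduct 14 (not isolated), via the cyclic keto ester 15 (not isolated), via the keto acid 16 (not isolated)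
Conditions: 13 (1.3 equiv), NaOMe (1.3 equiv), MeOH/THF, reflux; then aq. NaOH, reflux; then aq. HCl to pH 2, 70 °C
Reagents that add atoms: none
Why: Sodium dimethyl malonate adds 1,4 to the E-enone (bond C1'–C6', adduct 14), the methyl ketone of 14 is enolized and attacks one malonate ester in a Claisen condensation (bond C4'–C5'), and deprotonation of the β-dicarbonyl 15 to its delocalized enolate drives both reversible steps forward, after which hydroxide cleaves the remaining ester and the β-keto acid 16 loses CO2 on acidification. The closest known reaction type is the Michael–Claisen annulation of alk-3-en-2-ones (or of mesityl oxide, as in the dimedone synthesis) with malonates to 5-substituted cyclohexane-1,3-diones. The carbocycle that becomes ring A closes in a 6-(enolendo)-exo-trig mode, the enolate double bond C3'=C4' lying inside the forming ring, which is favoured for a six-membered ring. C1' is formed as a racemic stereocentre and C6' as a transient one, and neither needs control because C6' stops being a stereocentre on decarboxylation and C1' lies on the mirror plane of dione 17. The step needs 1,4- over 1,2-addition and C- over O-acylation: the soft, stabilized malonate anion and the unhindered β-carbon of the E-enone should secure the first, and the thermodynamic sink of the dione enolate under NaOMe the second. The benzyl ethers of ring B are inert to methoxide, hydroxide and brief dilute acid.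

**Step 8**
Reactants: 17 5-{14-[3,5-bis(benzyloxy)phenyl]tetradecyl}cyclohexane-1,3-dione
Product: 18 5-{14-[3,5-bis(benzyloxy)phenyl]tetradecyl}-3-methoxycyclohex-2-en-1-one (racemic)
Conditions: MeOH/toluene, TsOH (cat.), reflux
Reagents that add atoms: methanol, CO
Why: Acid-catalysed enol etherification of the β-diketone (a vinylogous Fischer esterification), which can give only one constitution because the two carbonyl groups of 17 are related by the mirror plane through C1' and C4'.

**Step 9**
Reactants: 18 5-{14-[3,5-bis(benzyloxy)phenyl]tetradecyl}-3-methoxycyclohex-2-en-1-one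
Product: 19 5-{14-[3,5-bis(benzyloxy)phenyl]tetradecyl}-3-methoxy-6-(phenylselanyl)cyclohex-2-en-1-one (racemic, mainly 5,6-trans)
Conditions: LiN(iPr)2 (1.1 equiv), THF, −78 °C; then PhSeCl, −78 °C
Reagents that add atoms: benzeneselenenyl chloride, Cl[Se]c1ccccc1
Why: Kinetic α'-deprotonation of the vinylogous ester at C2' (C6 of the enone) followed by α-selenenylation of the enolate, the selenium entering trans to the chain on C1' and so leaving the C1'–H syn to it.

**Step 10**
Reactants: 19 5-{14-[3,5-bis(benzyloxy)phenyl]tetradecyl}-3-methoxy-6-(phenylselanyl)cyclohex-2-en-1-one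
Product: 22 3-{14-[3,5-bis(benzyloxy)phenyl]tetradecyl}-5-methoxyphenol, via the selenoxide 20 (not isolated), via the cross-conjugated dienone 21 (not isolated)
Conditions: H2O2 (30% aq.), pyridine, CH2Cl2, 0 °C to rt
Reagents that add atoms: none
Why: Selenide oxidation and syn-selenoxide elimination towards the only β-hydrogen (on C1'), after which the cross-conjugated dienone tautomerizes to the aromatic 3-methoxyphenol.

**Step 11**
Reactants: 22 3-{14-[3,5-bis(benzyloxy)phenyl]tetradecyl}-5-methoxyphenol
Product: 23 5-[14-(3-hydroxy-5-methoxyphenyl)tetradecyl]benzene-1,3-diol (target)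
Conditions: H2 (1 atm), 10% Pd/C, EtOAc/MeOH, rt
Reagents that add atoms: none
Why: Catalytic hydrogenolysis of the two benzyl aryl ethers, the molecule holding no other reducible group and the methyl ether being stable.

**Compound list**

1 | 5-bromoresorcinol (5-bromobenzene-1,3-diol) | Oc1cc(O)cc(Br)c1 | starting material
2 | benzyl bromide | BrCc1ccccc1 | starting material
3 | 1,3-bis(benzyloxy)-5-bromobenzene | Brc1cc(OCc2ccccc2)cc(OCc2ccccc2)c1 | intermediate
4 | ω-pentadecalactone (oxacyclohexadecan-2-one) | O=C1CCCCCCCCCCCCCCO1 | starting material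
5 | 15-bromopentadecanoic acid | OC(=O)CCCCCCCCCCCCCCBr | intermediate
6 | methyl 15-bromopentadecanoate | COC(=O)CCCCCCCCCCCCCCBr | intermediate
7 | (15-methoxy-15-oxopentadecyl)zinc bromide | COC(=O)CCCCCCCCCCCCCC[Zn]Br | intermediate (not isolated)
8 | methyl 15-[3,5-bis(benzyloxy)phenyl]pentadecanoate | COC(=O)CCCCCCCCCCCCCCc1cc(OCc2ccccc2)cc(OCc2ccccc2)c1 | intermediate
9 | {15-[3,5-bis(benzyloxy)phenyl]-1-methoxypentadecyloxy}diisobutylalumane (racemic) | COC(O[Al](CC(C)C)CC(C)C)CCCCCCCCCCCCCCc1cc(OCc2ccccc2)cc(OCc2ccccc2)c1 | intermediate (not isolated)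
10 | 15-[3,5-bis(benzyloxy)phenyl]pentadecanal | O=CCCCCCCCCCCCCCCc1cc(OCc2ccccc2)cc(OCc2ccccc2)c1 | intermediate
11 | acetylmethylenetriphenylphosphorane | CC(=O)C=P(c1ccccc1)(c1ccccc1)c1ccccc1 | starting material
12 | (3E)-18-[3,5-bis(benzyloxy)phenyl]octadec-3-en-2-one | CC(=O)/C=C/CCCCCCCCCCCCCCc1cc(OCc2ccccc2)cc(OCc2ccccc2)c1 | intermediate
13 | dimethyl malonate | COC(=O)CC(=O)OC | starting material
14 | dimethyl 2-{18-[3,5-bis(benzyloxy)phenyl]-2-oxooctadecan-4-yl}propanedioate (racemic) | COC(=O)C(C(=O)OC)C(CC(C)=O)CCCCCCCCCCCCCCc1cc(OCc2ccccc2)cc(OCc2ccccc2)c1 | intermediate (not isolated)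
15 | methyl 6-{14-[3,5-bis(benzyloxy)phenyl]tetradecyl}-2,4-dioxocyclohexane-1-carboxylate (racemic; present as its sodium enolate) | COC(=O)C1C(=O)CC(=O)CC1CCCCCCCCCCCCCCc1cc(OCc2ccccc2)cc(OCc2ccccc2)c1 | intermediate (not isolated)
16 | 6-{14-[3,5-bis(benzyloxy)phenyl]tetradecyl}-2,4-dioxocyclohexane-1-carboxylic acid (racemic; present as its sodium salt until acidified) | OC(=O)C1C(=O)CC(=O)CC1CCCCCCCCCCCCCCc1cc(OCc2ccccc2)cc(OCc2ccccc2)c1 | intermediate (not isolated)
17 | 5-{14-[3,5-bis(benzyloxy)phenyl]tetradecyl}cyclohexane-1,3-dione | O=C1CC(=O)CC(CCCCCCCCCCCCCCc2cc(OCc3ccccc3)cc(OCc3ccccc3)c2)C1 | intermediate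
18 | 5-{14-[3,5-bis(benzyloxy)phenyl]tetradecyl}-3-methoxycyclohex-2-en-1-one (racemic) | COC1=CC(=O)CC(CCCCCCCCCCCCCCc2cc(OCc3ccccc3)cc(OCc3ccccc3)c2)C1 | intermediate
19 | 5-{14-[3,5-bis(benzyloxy)phenyl]tetradecyl}-3-methoxy-6-(phenylselanyl)cyclohex-2-en-1-one (racemic, mainly 5,6-trans, used as the mixture) | COC1=CC(=O)C([Se]c2ccccc2)C(CCCCCCCCCCCCCCc2cc(OCc3ccccc3)cc(OCc3ccccc3)c2)C1 | intermediate
20 | 6-(benzeneseleninyl)-5-{14-[3,5-bis(benzyloxy)phenyl]tetradecyl}-3-methoxycyclohex-2-en-1-one (diastereomer mixture) | COC1=CC(=O)C([Se](=O)c2ccccc2)C(CCCCCCCCCCCCCCc2cc(OCc3ccccc3)cc(OCc3ccccc3)c2)C1 | intermediate (not isolated)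
21 | 5-{14-[3,5-bis(benzyloxy)phenyl]tetradecyl}-3-methoxycyclohexa-2,5-dien-1-one | COC1=CC(=O)C=C(CCCCCCCCCCCCCCc2cc(OCc3ccccc3)cc(OCc3ccccc3)c2)C1 | intermediate (not isolated)
22 | 3-{14-[3,5-bis(benzyloxy)phenyl]tetradecyl}-5-methoxyphenol | COc1cc(O)cc(CCCCCCCCCCCCCCc2cc(OCc3ccccc3)cc(OCc3ccccc3)c2)c1 | intermediate
23 | 5-[14-(3-hydroxy-5-methoxyphenyl)tetradecyl]benzene-1,3-diol | COc1cc(O)cc(CCCCCCCCCCCCCCc2cc(O)cc(O)c2)c1 | target

**Step count and risks**

Total step count: 11. Longest linear sequence: 10 steps (lactone 4 to target 23, steps 2 to 11); step 1 is a one-step side branch that joins at step 4.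

Steps most likely to fail:

1. Step 7 (annulation). The enolizable enone may be consumed by base-induced self-condensation or double-bond migration before malonate adds. The Claisen closure may also stall if the long-chain sodium enolates precipitate from methanol. Fallback, setting out from aldehyde 10: Horner–Wadsworth–Emmons reaction with trimethyl phosphonoacetate (NaH, THF, 0 °C) should give methyl (2E)-17-[3,5-bis(benzyloxy)phenyl]heptadec-2-enoate F1, an acceptor with no enolizable ketone. Michael addition of methyl acetoacetate (NaOMe, MeOH/THF, reflux) should then give dimethyl 2-acetyl-3-{14-[3,5-bis(benzyloxy)phenyl]tetradecyl}pentanedioate F2. Its methyl ketone closes onto the CH2CO2Me ester in the same flask, the classical acetoacetate route to dihydroresorcinols. This closure gives the cyclic keto ester 15, where the fallback comes back to the route; 15 is saponified and decarboxylated through 16 to dione 17 as in step 7.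

2. Step 9 (α'-selenenylation, with step 10). Proton transfer between the enolate and the more acidic product selenide may lead to double selenenylation and returned 18. Electrophilic selenium species may also attack the electron-rich phenol ring during the oxidation. Fallback, setting out from enol ether 18: LiN(iPr)2 then Me3SiCl (THF, −78 °C) should give the silyl dienol ether 5-{14-[3,5-bis(benzyloxy)phenyl]tetradecyl}-1-methoxy-3-(trimethylsilyloxy)cyclohexa-1,3-diene F3. Saegusa–Ito dehydrogenation with Pd(OAc)2 in MeCN at rt should then give dienone 21, which tautomerizes to phenol 22, where the fallback comes back to the route with no selenium used.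

3. Step 5 (partial reduction). The aluminium hemiacetal may collapse before the quench, so that the aldehyde is reduced further to the primary alcohol and a mixture results. Fallback, setting out from ester 8: full reduction with LiAlH4 (THF, 0 °C) should give 15-[3,5-bis(benzyloxy)phenyl]pentadecan-1-ol F4. Oxidation with Dess–Martin periodinane (CH2Cl2, NaHCO3, rt) then comes back to the route at aldehyde 10.

**Further compounds**

F1 | step 7 | methyl (2E)-17-[3,5-bis(benzyloxy)phenyl]heptadec-2-enoate | COC(=O)/C=C/CCCCCCCCCCCCCCc1cc(OCc2ccccc2)cc(OCc2ccccc2)c1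
F2 | step 7 | dimethyl 2-acetyl-3-{14-[3,5-bis(benzyloxy)phenyl]tetradecyl}pentanedioate (diastereomer mixture) | COC(=O)CC(CCCCCCCCCCCCCCc1cc(OCc2ccccc2)cc(OCc2ccccc2)c1)C(C(C)=O)C(=O)OC
F3 | step 9 | 5-{14-[3,5-bis(benzyloxy)phenyl]tetradecyl}-1-methoxy-3-(trimethylsilyloxy)cyclohexa-1,3-diene (racemic) | COC1=CC(O[Si](C)(C)C)=CC(CCCCCCCCCCCCCCc2cc(OCc3ccccc3)cc(OCc3ccccc3)c2)C1
F4 | step 5 | 15-[3,5-bis(benzyloxy)phenyl]pentadecan-1-ol | OCCCCCCCCCCCCCCCc1cc(OCc2ccccc2)cc(OCc2ccccc2)c1
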